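Remark on the chemistry: the silyloxy-bearing carbon of the iodide is bonded directly to the radical carbon (it is the oxygen that is β) and keeps its configuration because none of its bonds is broken; the C7 oxygen is carried as a methoxymethyl acetal and not as an aryl silyl ether; 5-bromoresorcinol is assumed to be commercial and replaces the dimethoxy bromoarene, because the two ring methyls and the formyl group then enter by directed metalation and no methyl ether has to be cleaved later.

## Structural features

The target is a coumarin (benzo ring A fused to 2-pyranone ring B) whose benzo ring is fully substituted: C5 carries an (S)-2-hydroxypropyl chain (C1''–C3''), C6 and C8 carry methyl groups, C7 a phenol, and C4a/C8a the ring fusion. C3 of ring B is joined by an sp2–sp2 bond to C2' of a 6-methyl-2,3-dihydro-4H-pyran-4-one (ring C: O1', C2'=C3', C4' ketone, C5' methylene, C6' carbinol carbon, R). The two stereocentres, C2'' and C6', are both CH(CH3)–O units, lie ten bonds apart and cannot control one another, so each must be introduced on its own. Ring C is a vinylogous ester and a β-alkoxy ketone, which base opens by E1cB elimination with loss of the C6' configuration; the lactone and the acceptor carbon C4 do not tolerate hard nucleophiles. The C2'' hydroxyl sits peri to C4 and can add to it, and at the aldehyde stage it would close onto the formyl carbon as a lactol that dehydrates to a quinone methide. The real difficulty is twofold: a hexasubstituted benzene in which every substituent must be placed regiospecifically, and a 1,3-dioxygenated six-carbon unit at C3 whose stereocentre must survive its own ring closure. The key step exploits the position of the C4' carbonyl carbon between the alkene carbon C3' and the C5' methylene. It can therefore enter as carbon monoxide between a terminal alkyne carbon on the coumarin and the CH2 of a 2-silyloxypropyl iodide, whose oxygen later becomes O1'.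

## Logic of the disconnections

27 is cut at the O1'–C2' bond of ring C and at its three O-protecting bonds, which leads through 26 to 25. The dihydropyranone is the oxa-Michael adduct of a β-hydroxy ynone, and closing it last keeps the base-sensitive ring out of every earlier step. The gain is an acyclic, fully masked ynone. The forward step must unmask three oxygens and close the ring under acid only, without addition of the C2'' hydroxyl to C4.

25 is cut at C3'–C4' and C4'–C5', giving 20, 24 and 23. The ketone carbon is the only atom between an sp carbon and a methylene, so it can be 24. The molecule falls into the complete coumarin and a three-carbon chiral-pool iodide, and no stereocentre has to be created. The forward step must carbonylate faster than it couples directly, must not add radicals to C4, and must find no free phenol. For this reason the C7 oxygen in 20 is an acetal that also survives base, water and light.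

23 is cut at O–Si and C–I, giving 22 and then 21. Iodide opens the epoxide at its CH2, so the R centre is never touched. The demand is only regioselective opening.

20 is cut at the alkynyl C–Si bond (19) and then at C3–C(sp), giving 17 and 18. A Sonogashira coupling on a vinylic bromide α to a lactone carbonyl is reliable. The desilylation must spare the alkyl silyl ether and the acetal, which a carbonate in methanol does.

17 is cut at C3–Br to 15 (through 16). Addition–elimination puts the halogen on the only carbon of the molecule that can take it, since ring A has no free position. The demand is that the benzylic C4 position of 16 eliminates before the neighbouring silyloxy oxygen can attack it.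

15 is cut at C3=C4 and O1–C2 to 13 (through 14). An intramolecular Wittig reaction of the phenol-bound ylide forms ring B with the cis geometry built in. It needs exactly one free phenol (at C8a) and a masked C2'' oxygen so that the aldehyde stays open-chain.

13 is cut at the O–CH2 bond of the acetal next to the formyl group, giving 12. The two acetals of 12 differ only in their distance from the aldehyde, so chelation must do the differentiation.

12 is cut at three ring C–C bonds (C4a–CHO, C6–CH3, C8–CH3), passing 10 and 8 to 6 (through 11, 9 and 7). Each bond is made by directed ortho-metalation beside an acetal oxygen. The order follows acidity and compatibility: first the position between both oxygens, then one of the two equivalent positions, and the formyl group last because it would not survive a further lithiation.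

6 is cut at O–Si (5) and at the aryl–CH2 bond C5–C1'', giving 2 and 3 (through 4). An aryl Grignard reagent opens the epoxide at the unsubstituted carbon, so C2'' comes from the chiral pool. The demand is clean regioselectivity and no halohydrin formation.

2 is cut at two O–CH2 bonds to 1. The acetals are protecting groups, the directing groups for three metalations and, at C7, the group that lasts to the final step.

## Other disconnections considered

Alternative 1: The cut is the C4a–C5 bond of ring A, which unravels the arene into the acyclic triketo ester A1. In the forward step a mild base would let the C4a methylene of A1, flanked by the ester and a ketone, add to the C5 carbonyl. Loss of water and enolisation would give the resorcylate A2 with all six ring substituents in place.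
- In favour: the substitution pattern follows from the chain and is not a question of arene regiochemistry, the ring methyls come with propionate-type units, and no metalation is needed. On regiochemical certainty of ring A this alternative is the equal of the chosen plan or better.
- Against: A1 has three ketones and two epimerisable α-methyl carbons and can close in other modes (the C1'' methylene on the C8a carbonyl, or an enol onto the ester to give a pyranone). Its C5 ketone has the silyloxy group in the β position, so base can expel silanolate.
- Comparison: the assembly of A1 by repeated Claisen-type acylations of polyanions is not shorter than steps 1 to 6. After A2 the ester must still be brought to the aldehyde level beside two free phenols, one phenol must be told from the other, and ring C remains to be made, for which the same alkyne and carbonylation would be needed. Mechanistically, the mode selectivity of polyketo ester aldol closures depends on the substrate, whereas each metalation of the chosen route has one predictable site. In step count the two ways to the salicylaldehyde stage are about level.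

Alternative 2: The cut removes both carbon substituents of the C4a–C5 edge at once (C4a–C4 and C5–C1''), leaving the aryne A4, which fluoride would release from the silyl triflate A3. In the forward step the carbanion of dimethyl malonate A5 adds to C5 of A4, the aryl anion formed at C4a attacks one ester carbonyl, and the four-membered intermediate opens to the homophthalate A6. No ring remains.
- In favour: two C–C bonds are made at the most crowded edge of the ring in one metal-free step, and the C8a methoxy group steers the nucleophile to the distal C5. In bond-forming efficiency at this edge the alternative is better than the chosen plan, which needs steps 2 and 6 for the same two bonds.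
- Against: A3 is itself a hexasubstituted benzene whose preparation costs at least as much as that of 10, and the aryne is flanked by a methyl and a methoxy group, which slows addition of a bulky nucleophile. A6 is also far from the salicylaldehyde. Its two esters must be differentiated, the acetic ester turned into a methyl ketone and reduced enantioselectively, the benzoate reduced to the aldehyde, and two hindered methyl ethers cleaved by a strong Lewis acid beside a secondary alcohol.
- Comparison: the C2'' stereocentre would come from a catalyst, whereas in the chosen route it is bought with 3 and no bond to it is ever formed or broken. The alternative needs more steps overall and leaves ring C untouched.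

Alternative 3: The cut is made in ring C at C5'–C6' and O1'–C2'. The ring would come from the bis(silyloxy)diene A8, obtained by double enol silylation of the coumarin-3-yl 1,3-diketone A7, and from acetaldehyde A9. In the forward step a chiral titanium–binaphtholate Lewis acid (tetravalent titanium) would promote vinylogous Mukaiyama aldol addition of the terminal carbon of A8 to A9. Acid would then close the δ-hydroxy β-diketone to A10, with C6' set by the catalyst.
- In favour: ring and stereocentre are formed together, and neither pressurised carbon monoxide nor photochemistry is needed. A7 could come directly from a salicylaldehyde of the type of 13 by a Knoevenagel-type condensation with an acetoacetyl donor, which would save the bromination, the Sonogashira coupling and the alkyne desilylation. In step economy this alternative is better than the chosen plan.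
- Against: A9 is the least favourable aldehyde for such catalysts (small, volatile, enolisable, with little to distinguish its faces), so the enantiomeric purity at C6' is uncertain. Because the other stereocentre is remote, any shortfall would appear as a diastereomer that is hard to remove. The internal enol ether of A8 is conjugated to the electron-poor coumarin, and the lactone and diketone oxygens can bind titanium. A10 also still carries the aryl silyl ether whose lability toward base is the reason for the acetal in the chosen route.
- Comparison: both plans reach ring C by the C6' oxygen closing on C2'. The alternative relies on an enantioselective catalyst working on a difficult aldehyde; the chosen plan uses a coupling in which no bond to the stereocentre is made, and pays about three more steps for that certainty.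

Key step: step 14

## Route

Step 1
Reactants: 1 5-bromobenzene-1,3-diol (5-bromoresorcinol)
Product: 2 1-bromo-3,5-bis(methoxymethoxy)benzene
Conditions: MOMCl, i-Pr2NEt, CH2Cl2, 0 °C to rt
Reagents that add atoms: chloromethyl methyl ether, COCCl
Why: Double Williamson-type O-alkylation of the phenols with the α-chloro ether; the acetals resist the organomagnesium and organolithium reagents that follow and act as ortho-directing groups.

Step 2
Reactants: 2; 3 (S)-2-methyloxirane [(S)-propylene oxide]
Product: 5 (S)-1-[3,5-bis(methoxymethoxy)phenyl]propan-2-ol, via arylmagnesium bromide 4 (not isolated)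
Conditions: Mg, THF, 50 °C; then CuI (10 mol%), 3, −30 to 0 °C; aq. NH4Cl
Reagents that add atoms: none
Why: Magnesium insertion gives the aryl Grignard reagent, and copper-catalysed SN2 opening of the epoxide at its unsubstituted carbon forms the C5–C1'' bond. No bond to the stereocentre is broken, so the S configuration of 3 is carried into the carbinol.

Step 3
Reactants: 5
Product: 6 (S)-{1-[3,5-bis(methoxymethoxy)phenyl]propan-2-yloxy}(tert-butyl)dimethylsilane
Conditions: TBSCl, imidazole, DMF, rt
Reagents that add atoms: tert-butyldimethylsilyl chloride, CC(C)(C)[Si](C)(C)Cl
Why: Standard silylation of a secondary alcohol; the silyl ether keeps the oxygen from quenching the lithiations and later from closing onto the formyl group as a lactol.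

Step 4
Reactants: 6
Product: 8 (S)-{1-[3,5-bis(methoxymethoxy)-4-methylphenyl]propan-2-yloxy}(tert-butyl)dimethylsilane, via 4-lithio arene 7 (not isolated)
Conditions: n-BuLi, THF, 0 °C; then MeI, −78 °C to rt
Reagents that add atoms: iodomethane, CI
Why: Directed ortho-metalation: the hydrogen between the two acetal oxygens is the most acidic and doubly coordinated, so lithiation occurs there and methylation installs the future C8 methyl.

Step 5
Reactants: 8
Product: 10 (S)-{1-[3,5-bis(methoxymethoxy)-2,4-dimethylphenyl]propan-2-yloxy}(tert-butyl)dimethylsilane, via 2-lithio arene 9 (not isolated)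
Conditions: s-BuLi, TMEDA, THF, −78 °C; then MeI, −78 to 0 °C
Reagents that add atoms: iodomethane, CI
Why: Second directed ortho-metalation at one of the two equivalent positions beside an acetal oxygen gives the future C6 methyl; the low temperature limits migration of the silyl group to the neighbouring aryllithium.

Step 6
Reactants: 10
Product: 12 2-[(S)-2-(tert-butyldimethylsilyloxy)propyl]-4,6-bis(methoxymethoxy)-3,5-dimethylbenzaldehyde, via 6-lithio arene 11 (not isolated)
Conditions: s-BuLi, TMEDA, THF, −78 °C; then DMF, −78 to 0 °C; aq. NH4Cl
Reagents that add atoms: N,N-dimethylformamide, CN(C)C=O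
Why: Third directed ortho-metalation at the last ring hydrogen followed by formylation with DMF completes the hexasubstituted ring and supplies the carbon that becomes C4.

Step 7
Reactants: 12
Product: 13 2-[(S)-2-(tert-butyldimethylsilyloxy)propyl]-6-hydroxy-4-(methoxymethoxy)-3,5-dimethylbenzaldehyde
Conditions: MgBr2·OEt2, Et2O–toluene, 0 °C to rt; H2O
Reagents that add atoms: none
Why: Chelation-assisted Lewis acid cleavage of an aryl acetal: magnesium held between the formyl oxygen and the ortho acetal oxygen activates only that acetal toward bromide, while the unchelated C7 acetal and the silyl ether should remain.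

Step 8
Reactants: 13
Product: 15 5-[(S)-2-(tert-butyldimethylsilyloxy)propyl]-7-(methoxymethoxy)-6,8-dimethyl-2H-chromen-2-one, via aryl phosphoranylideneacetate 14 (not isolated)
Conditions: Ph3P=C=C=O, toluene, 110 °C
Reagents that add atoms: (triphenylphosphoranylidene)ketene, O=C=C=P(c1ccccc1)(c1ccccc1)c1ccccc1
Why: The phenol adds to the ketene ylide to give an ester-stabilised ylide, and intramolecular Wittig olefination with the neighbouring aldehyde closes ring B; the ring enforces the cis geometry that an intermolecular Wittig reaction would not give.

Step 9
Reactants: 15
Product: 17 3-bromo-5-[(S)-2-(tert-butyldimethylsilyloxy)propyl]-7-(methoxymethoxy)-6,8-dimethyl-2H-chromen-2-one, via trans-3,4-dibromochromanone 16 (not isolated)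
Conditions: Br2, CH2Cl2, −20 °C; then Et3N, 0 °C
Reagents that add atoms: bromine, BrBr
Why: Addition of bromine across C3=C4 and base-induced loss of HBr (acidic C3–H, benzylic C4–Br) is the classical route to 3-bromocoumarins; ring A has no free position, so ring bromination cannot compete.

Step 10
Reactants: 17; 18 ethynyltrimethylsilane (trimethylsilylacetylene)
Product: 19 5-[(S)-2-(tert-butyldimethylsilyloxy)propyl]-7-(methoxymethoxy)-6,8-dimethyl-3-[(trimethylsilyl)ethynyl]-2H-chromen-2-one
Conditions: PdCl2(PPh3)2 (3 mol%), CuI (6 mol%), Et3N, THF, 50 °C
Reagents that add atoms: none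
Why: Sonogashira coupling of an electron-poor vinylic bromide α to the lactone carbonyl, a substrate class on which oxidative addition is fast.

Step 11
Reactants: 19
Product: 20 5-[(S)-2-(tert-butyldimethylsilyloxy)propyl]-3-ethynyl-7-(methoxymethoxy)-6,8-dimethyl-2H-chromen-2-one
Conditions: K2CO3 (cat.), MeOH–THF, 0 °C
Reagents that add atoms: none
Why: Carbonate-catalysed methanolysis of the alkynyl C–Si bond; the alkyl silyl ether and the acetal are inert here, whereas an aryl silyl ether at C7 would be at risk.

Step 12
Reactants: 21 (R)-2-methyloxirane [(R)-propylene oxide]
Product: 22 (R)-1-iodopropan-2-ol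
Conditions: LiI, AcOH, THF, 0 °C to rt
Reagents that add atoms: lithium iodide, [Li+].[I-]
Why: Acid-assisted SN2 opening of the epoxide by iodide at the unsubstituted carbon (halohydrin formation); the stereocentre is not involved and stays R.

Step 13
Reactants: 22
Product: 23 (R)-tert-butyl[(1-iodopropan-2-yl)oxy]dimethylsilane
Conditions: TBSCl, imidazole, CH2Cl2, 0 °C to rt
Reagents that add atoms: tert-butyldimethylsilyl chloride, CC(C)(C)[Si](C)(C)Cl
Why: Silylation of the iodohydrin under weakly basic conditions that do not reclose the epoxide.

Step 14
Reactants: 20; 23; 24 carbon monoxide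
Product: 25 3-[(5R)-5-(tert-butyldimethylsilyloxy)-3-oxohex-1-yn-1-yl]-5-[(S)-2-(tert-butyldimethylsilyloxy)propyl]-7-(methoxymethoxy)-6,8-dimethyl-2H-chromen-2-one
Conditions: PdCl2(PPh3)2 (5 mol%), Et3N, CO (40 atm), benzene–H2O, hν (blue LED, ca. 450 nm), rt
Reagents that add atoms: none
Why: The divalent palladium precatalyst is reduced in situ to zerovalent palladium, which under visible light transfers an electron to the C–I bond of 23 and releases a primary alkyl radical together with a monovalent palladium iodide. Under 40 atm of 24 the radical is carbonylated faster than it can recombine with palladium, so neither direct alkyl–alkynyl coupling nor β-silyloxy elimination from an alkylpalladium species should compete. The acyl radical is captured by palladium (or by iodine atom transfer followed by oxidative addition) to give an acylpalladium iodide, which takes up the acetylide formed from 20 and Et3N and reductively eliminates the ynone, forming C3'–C4' and C4'–C5'. The closest known reaction type is the palladium-catalysed, light-promoted carbonylative Sonogashira-type coupling of alkyl iodides with terminal arylalkynes. No ring is closed and no stereocentre is created; the silyloxy-bearing carbon next to the radical centre has none of its bonds broken and keeps the R configuration bought with 21. The selectivity needed is reaction at the alkyne C–H and not at C4 of the coumarin: the alkyl and acyl radicals are nucleophilic, but C4 is shielded by the peri C5 side chain, and an excess of 23 over dilute 20 favours capture by palladium. The C7 oxygen is an acetal, so no phenoxide can intercept the acylpalladium as an aryl ester, and irradiation at 450 nm lies outside the coumarin absorption band and so avoids [2+2] photodimerisation.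

Step 15
Reactants: 25
Product: 27 7-hydroxy-5-[(2S)-2-hydroxypropyl]-6,8-dimethyl-3-[(6R)-6-methyl-4-oxo-5,6-dihydro-4H-pyran-2-yl]-2H-chromen-2-one, via triol ynone 26 (not isolated)
Conditions: TsOH·H2O, MeOH, rt to 40 °C
Reagents that add atoms: none
Why: Acidic methanolysis removes both silyl ethers and the aryl acetal, and the freed C6' hydroxyl adds to C2' of the protonated ynone in a 6-endo-dig oxa-Michael closure (acid-mediated cyclisation of β-hydroxy ynones to 2,3-dihydro-4H-pyran-4-ones). Base is avoided because it would open the β-oxy ketone by E1cB elimination; the new C–O bond is at C2', so the C6' configuration is untouched.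

## Compound list

1 | 5-bromobenzene-1,3-diol (5-bromoresorcinol) | Oc1cc(O)cc(Br)c1 | starting material
2 | 1-bromo-3,5-bis(methoxymethoxy)benzene | COCOc1cc(Br)cc(OCOC)c1 | intermediate
3 | (S)-2-methyloxirane | C[C@H]1CO1 | starting material
4 | [3,5-bis(methoxymethoxy)phenyl]magnesium bromide | COCOc1cc([Mg]Br)cc(OCOC)c1 | intermediate
5 | (S)-1-[3,5-bis(methoxymethoxy)phenyl]propan-2-ol | COCOc1cc(C[C@H](C)O)cc(OCOC)c1 | intermediate
6 | (S)-{1-[3,5-bis(methoxymethoxy)phenyl]propan-2-yloxy}(tert-butyl)dimethylsilane | COCOc1cc(C[C@H](C)O[Si](C)(C)C(C)(C)C)cc(OCOC)c1 | intermediate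
7 | {4-[(S)-2-(tert-butyldimethylsilyloxy)propyl]-2,6-bis(methoxymethoxy)phenyl}lithium | COCOc1cc(C[C@H](C)O[Si](C)(C)C(C)(C)C)cc(OCOC)c1[Li] | intermediate
8 | (S)-{1-[3,5-bis(methoxymethoxy)-4-methylphenyl]propan-2-yloxy}(tert-butyl)dimethylsilane | COCOc1cc(C[C@H](C)O[Si](C)(C)C(C)(C)C)cc(OCOC)c1C | intermediate
9 | {6-[(S)-2-(tert-butyldimethylsilyloxy)propyl]-2,4-bis(methoxymethoxy)-3-methylphenyl}lithium | COCOc1cc(C[C@H](C)O[Si](C)(C)C(C)(C)C)c([Li])c(OCOC)c1C | intermediate
10 | (S)-{1-[3,5-bis(methoxymethoxy)-2,4-dimethylphenyl]propan-2-yloxy}(tert-butyl)dimethylsilane | COCOc1cc(C[C@H](C)O[Si](C)(C)C(C)(C)C)c(C)c(OCOC)c1C | intermediate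
11 | {6-[(S)-2-(tert-butyldimethylsilyloxy)propyl]-2,4-bis(methoxymethoxy)-3,5-dimethylphenyl}lithium | COCOc1c([Li])c(C[C@H](C)O[Si](C)(C)C(C)(C)C)c(C)c(OCOC)c1C | intermediate
12 | 2-[(S)-2-(tert-butyldimethylsilyloxy)propyl]-4,6-bis(methoxymethoxy)-3,5-dimethylbenzaldehyde | COCOc1c(C=O)c(C[C@H](C)O[Si](C)(C)C(C)(C)C)c(C)c(OCOC)c1C | intermediate
13 | 2-[(S)-2-(tert-butyldimethylsilyloxy)propyl]-6-hydroxy-4-(methoxymethoxy)-3,5-dimethylbenzaldehyde | Oc1c(C=O)c(C[C@H](C)O[Si](C)(C)C(C)(C)C)c(C)c(OCOC)c1C | intermediate
14 | {3-[(S)-2-(tert-butyldimethylsilyloxy)propyl]-2-formyl-5-(methoxymethoxy)-4,6-dimethylphenyl} (triphenylphosphoranylidene)acetate | O=Cc1c(C[C@H](C)O[Si](C)(C)C(C)(C)C)c(C)c(OCOC)c(C)c1OC(=O)C=P(c1ccccc1)(c1ccccc1)c1ccccc1 | intermediate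
15 | 5-[(S)-2-(tert-butyldimethylsilyloxy)propyl]-7-(methoxymethoxy)-6,8-dimethyl-2H-chromen-2-one | Cc1c(OCOC)c(C)c2oc(=O)ccc2c1C[C@H](C)O[Si](C)(C)C(C)(C)C | intermediate
16 | trans-3,4-dibromo-5-[(S)-2-(tert-butyldimethylsilyloxy)propyl]-7-(methoxymethoxy)-6,8-dimethylchroman-2-one (C3 and C4 configuration not controlled) | Cc1c(OCOC)c(C)c2OC(=O)C(Br)C(Br)c2c1C[C@H](C)O[Si](C)(C)C(C)(C)C | intermediate
17 | 3-bromo-5-[(S)-2-(tert-butyldimethylsilyloxy)propyl]-7-(methoxymethoxy)-6,8-dimethyl-2H-chromen-2-one | Cc1c(OCOC)c(C)c2oc(=O)c(Br)cc2c1C[C@H](C)O[Si](C)(C)C(C)(C)C | intermediate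
18 | ethynyltrimethylsilane | C#C[Si](C)(C)C | starting material
19 | 5-[(S)-2-(tert-butyldimethylsilyloxy)propyl]-7-(methoxymethoxy)-6,8-dimethyl-3-[(trimethylsilyl)ethynyl]-2H-chromen-2-one | Cc1c(OCOC)c(C)c2oc(=O)c(C#C[Si](C)(C)C)cc2c1C[C@H](C)O[Si](C)(C)C(C)(C)C | intermediate
20 | 5-[(S)-2-(tert-butyldimethylsilyloxy)propyl]-3-ethynyl-7-(methoxymethoxy)-6,8-dimethyl-2H-chromen-2-one | Cc1c(OCOC)c(C)c2oc(=O)c(C#C)cc2c1C[C@H](C)O[Si](C)(C)C(C)(C)C | intermediate
21 | (R)-2-methyloxirane | C[C@@H]1CO1 | starting material
22 | (R)-1-iodopropan-2-ol | C[C@H](CI)O | intermediate
23 | (R)-tert-butyl[(1-iodopropan-2-yl)oxy]dimethylsilane | C[C@H](CI)O[Si](C)(C)C(C)(C)C | intermediate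
24 | carbon monoxide | [C-]#[O+] | starting material
25 | 3-[(5R)-5-(tert-butyldimethylsilyloxy)-3-oxohex-1-yn-1-yl]-5-[(S)-2-(tert-butyldimethylsilyloxy)propyl]-7-(methoxymethoxy)-6,8-dimethyl-2H-chromen-2-one | Cc1c(OCOC)c(C)c2oc(=O)c(C#CC(=O)C[C@@H](C)O[Si](C)(C)C(C)(C)C)cc2c1C[C@H](C)O[Si](C)(C)C(C)(C)C | intermediate
26 | 7-hydroxy-3-[(5R)-5-hydroxy-3-oxohex-1-yn-1-yl]-5-[(S)-2-hydroxypropyl]-6,8-dimethyl-2H-chromen-2-one | Cc1c(O)c(C)c2oc(=O)c(C#CC(=O)C[C@@H](C)O)cc2c1C[C@H](C)O | intermediate
27 | 7-hydroxy-5-[(2S)-2-hydroxypropyl]-6,8-dimethyl-3-[(6R)-6-methyl-4-oxo-5,6-dihydro-4H-pyran-2-yl]-2H-chromen-2-one | Cc1c(O)c(C)c2oc(=O)c(C3=CC(=O)C[C@@H](C)O3)cc2c1C[C@H](C)O | target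

## Step count and least certain steps

Total step count: 15. Longest linear sequence: 13 (steps 1 to 11, then 14 and 15); the iodide 23 is made in a two-step branch (steps 12 and 13).

Step 14 (key step). Most likely to go wrong: addition of the alkyl or acyl radical to the electron-poor C3=C4 bond or to the ynone already formed, and recombination of the alkyl radical with palladium before carbonylation, which leads to direct coupling or β-elimination. The cause is that the coumarin is a radical acceptor and a chromophore and that carbon monoxide capture depends on pressure. The fallback leaves the radical carbonylation for a two-electron acyl Sonogashira coupling. It sets out from 20 and returns at 25. Commercial methyl (R)-3-hydroxybutanoate F1 is silylated (TBSCl, imidazole) to methyl (R)-3-(tert-butyldimethylsilyloxy)butanoate F2. Saponification (LiOH, THF–H2O) gives (R)-3-(tert-butyldimethylsilyloxy)butanoic acid F3, and oxalyl chloride with catalytic DMF gives (R)-3-(tert-butyldimethylsilyloxy)butanoyl chloride F4. F4 is then coupled with 20 (PdCl2(PPh3)2, CuI, Et3N, THF, rt) to give 25, with the C6' configuration now drawn from the hydroxybutanoate.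

Step 7. Most likely to go wrong: loss of the second acetal, or incomplete cleavage of the first. The unchelated C7 acetal is twisted out of the ring plane by its two ortho methyls and may be more labile than expected. The fallback replaces selective deprotection by full deprotection and selective reprotection. It sets out from 12 and returns at 13. Both aryl acetals are removed with TMSOTf and 2,2'-bipyridyl followed by water, conditions that spare alkyl silyl ethers, to give 2-[(S)-2-(tert-butyldimethylsilyloxy)propyl]-4,6-dihydroxy-3,5-dimethylbenzaldehyde F5. The hydroxyl para to the formyl group, which is not hydrogen-bonded and is the more acidic, is then alkylated alone (MOMCl, K2CO3, acetone) to give 13.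

Step 9. Most likely to go wrong: capture of the benzylic C4 position of 16, or of the cation that precedes it, by the neighbouring C2'' silyloxy oxygen with loss of the silyl group and closure of a six-membered ether, or acid-induced loss of the acetal. C4 is a para-oxygenated benzylic centre with a nucleophile five atoms away. The fallback avoids any electrophile at C3=C4. It sets out from 15 and returns at 19. Deprotonative zincation at C3 with TMPZnCl·LiCl (THF, 25 °C) gives the 3-(chlorozincio)coumarin F6, iodine gives the 3-iodocoumarin F7, and Sonogashira coupling of F7 with 18 under the conditions of step 10 gives 19.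

Step 6 (the same concern applies to step 5). Most likely to go wrong: migration of the silyl group from oxygen to the adjacent lithiated ring carbon, or deprotonation of a benzylic methyl in place of the last, crowded ring hydrogen. The fallback places the metal by electrophilic halogenation and halogen–lithium exchange. It sets out from 10 and returns at 12. Bromination with NBS (MeCN, 0 °C) at the only free ring position gives the aryl bromide F8. Bromine–lithium exchange (n-BuLi, THF, −78 °C, a few minutes) gives 11 without an excess of strong base or any warming, and DMF then gives 12.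

Step 15. Most likely to go wrong: incomplete closure of 26, addition of the C2'' hydroxyl to C4 (now activated by the ynone), or slow cleavage of the hindered acetal with decomposition of ring C on prolonged exposure to acid. The fallback closes ring C by addition–elimination and not by attack on the alkyne. It sets out from 25 and returns at 27. Conjugate addition of Et2NH (THF, rt) gives the β-(diethylamino)enone F9, and aqueous HCl in THF then removes the three protecting groups and lets the C6' hydroxyl displace diethylamine at C2' to give 27.

## Further compounds

F1 | step 14 | methyl (R)-3-hydroxybutanoate | C[C@@H](O)CC(=O)OC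
F2 | step 14 | methyl (R)-3-(tert-butyldimethylsilyloxy)butanoate | C[C@H](CC(=O)OC)O[Si](C)(C)C(C)(C)C
F3 | step 14 | (R)-3-(tert-butyldimethylsilyloxy)butanoic acid | C[C@H](CC(=O)O)O[Si](C)(C)C(C)(C)C
F4 | step 14 | (R)-3-(tert-butyldimethylsilyloxy)butanoyl chloride | C[C@H](CC(=O)Cl)O[Si](C)(C)C(C)(C)C
F5 | step 7 | 2-[(S)-2-(tert-butyldimethylsilyloxy)propyl]-4,6-dihydroxy-3,5-dimethylbenzaldehyde | Oc1c(C=O)c(C[C@H](C)O[Si](C)(C)C(C)(C)C)c(C)c(O)c1C
F6 | step 9 | {5-[(S)-2-(tert-butyldimethylsilyloxy)propyl]-7-(methoxymethoxy)-6,8-dimethyl-2-oxo-2H-chromen-3-yl}zinc chloride | Cc1c(OCOC)c(C)c2oc(=O)c([Zn]Cl)cc2c1C[C@H](C)O[Si](C)(C)C(C)(C)C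
F7 | step 9 | 5-[(S)-2-(tert-butyldimethylsilyloxy)propyl]-3-iodo-7-(methoxymethoxy)-6,8-dimethyl-2H-chromen-2-one | Cc1c(OCOC)c(C)c2oc(=O)c(I)cc2c1C[C@H](C)O[Si](C)(C)C(C)(C)C
F8 | step 6 | (S)-{1-[2-bromo-3,5-bis(methoxymethoxy)-4,6-dimethylphenyl]propan-2-yloxy}(tert-butyl)dimethylsilane | COCOc1c(Br)c(C[C@H](C)O[Si](C)(C)C(C)(C)C)c(C)c(OCOC)c1C
F9 | step 15 | 3-[(5R)-5-(tert-butyldimethylsilyloxy)-1-(diethylamino)-3-oxohex-1-en-1-yl]-5-[(S)-2-(tert-butyldimethylsilyloxy)propyl]-7-(methoxymethoxy)-6,8-dimethyl-2H-chromen-2-one | Cc1c(OCOC)c(C)c2oc(=O)c(C(N(CC)CC)=CC(=O)C[C@@H](C)O[Si](C)(C)C(C)(C)C)cc2c1C[C@H](C)O[Si](C)(C)C(C)(C)C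
A1 | alternative 1 | methyl (9S)-9-(tert-butyldimethylsilyloxy)-4,6-dimethyl-3,5,7-trioxodecanoate | COC(=O)CC(=O)C(C)C(=O)C(C)C(=O)C[C@H](C)O[Si](C)(C)C(C)(C)C
A2 | alternative 1 | methyl 2,4-dihydroxy-3,5-dimethyl-6-[(S)-2-(tert-butyldimethylsilyloxy)propyl]benzoate | COC(=O)c1c(O)c(C)c(O)c(C)c1C[C@H](C)O[Si](C)(C)C(C)(C)C
A3 | alternative 2 | 3,5-dimethoxy-2,4-dimethyl-6-(trimethylsilyl)phenyl trifluoromethanesulfonate | COc1c(C)c(OC)c(C)c(OS(=O)(=O)C(F)(F)F)c1[Si](C)(C)C
A4 | alternative 2 | 1,2-didehydro-3,5-dimethoxy-4,6-dimethylbenzene | COC1=C(C)C(OC)=C(C)C#C1
A5 | alternative 2 | dimethyl malonate | COC(=O)CC(=O)OC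
A6 | alternative 2 | methyl 4,6-dimethoxy-2-(2-methoxy-2-oxoethyl)-3,5-dimethylbenzoate | COC(=O)Cc1c(C)c(OC)c(C)c(OC)c1C(=O)OC
A7 | alternative 3 | 1-{7-(tert-butyldimethylsilyloxy)-5-[(S)-2-(tert-butyldimethylsilyloxy)propyl]-6,8-dimethyl-2-oxo-2H-chromen-3-yl}butane-1,3-dione | Cc1c(O[Si](C)(C)C(C)(C)C)c(C)c2oc(=O)c(C(=O)CC(C)=O)cc2c1C[C@H](C)O[Si](C)(C)C(C)(C)C
A8 | alternative 3 | 3-[1,3-bis(trimethylsilyloxy)buta-1,3-dien-1-yl]-7-(tert-butyldimethylsilyloxy)-5-[(S)-2-(tert-butyldimethylsilyloxy)propyl]-6,8-dimethyl-2H-chromen-2-one | Cc1c(O[Si](C)(C)C(C)(C)C)c(C)c2oc(=O)c(C(O[Si](C)(C)C)=CC(=C)O[Si](C)(C)C)cc2c1C[C@H](C)O[Si](C)(C)C(C)(C)C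
A9 | alternative 3 | acetaldehyde | CC=O
A10 | alternative 3 | 7-(tert-butyldimethylsilyloxy)-5-[(S)-2-(tert-butyldimethylsilyloxy)propyl]-6,8-dimethyl-3-[(6R)-6-methyl-4-oxo-5,6-dihydro-4H-pyran-2-yl]-2H-chromen-2-one | Cc1c(O[Si](C)(C)C(C)(C)C)c(C)c2oc(=O)c(C3=CC(=O)C[C@@H](C)O3)cc2c1C[C@H](C)O[Si](C)(C)C(C)(C)C
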